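**Assumption 1:** the target SMILES has no stereocentre and no stereogenic double bond, so the compound is achiral and "single enantiomer" needs no stereocontrol.
**Assumption 2:** the three O-demethylations in step 4 are written in the most plausible order (ring A, then ring B, then ring C); any order converges on 13.

## Retrosynthetic overview
1. Target 14 ⇐ tetramethyl ether 10 by thiolate O-demethylation: one methyl is lost per ring, and ring A stops at the mono-ether because its phenoxide blocks a second cleavage.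
2. 10 ⇐ stilbene diarylcarbinol 8 by one hydrogenation (C=C saturation plus benzhydrol C–O hydrogenolysis).
3. 8 ⇐ aryl bromide 4 + 4-methoxybenzaldehyde 5 by Br–Li exchange and 1,2-addition, which places the benzylic carbon exactly between the two ring-A oxygens.
4. 4 ⇐ 4-bromo-3,5-dimethoxybenzaldehyde 1 + diethyl (3-methoxybenzyl)phosphonate 2 by Horner–Wadsworth–Emmons olefination.
5. No ring is formed: all three benzene rings are bought. Ring A is joined to ring B first (step 1), then to ring C (step 2).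

## Route

Step 1
Reactants: 1 4-bromo-3,5-dimethoxybenzaldehyde; 2 diethyl (3-methoxybenzyl)phosphonate
Product: 4 (E)-2-bromo-1,3-dimethoxy-5-[2-(3-methoxyphenyl)ethenyl]benzene, via phosphonate carbanion 3 (not isolated)
Conditions: KOtBu (1.2 equiv), THF, 0 °C, 20 min; then 1, 0 °C → rt
Reagents that add atoms: none
Why: Horner–Wadsworth–Emmons olefination of a non-enolisable aryl aldehyde with a benzylic phosphonate carbanion gives the E-stilbene reliably (the alkene geometry is irrelevant because it is hydrogenated in step 3), and the aryl bromide and methyl ethers are inert to KOtBu at rt.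

Step 2
Reactants: 4 (E)-2-bromo-1,3-dimethoxy-5-[2-(3-methoxyphenyl)ethenyl]benzene; 5 4-methoxybenzaldehyde
Product: 8 {2,6-dimethoxy-4-[(E)-2-(3-methoxyphenyl)ethenyl]phenyl}(4-methoxyphenyl)methanol (racemic), via aryllithium 6 (not isolated), via lithium alkoxide 7 (not isolated)
Conditions: n-BuLi (1.05 equiv), THF, −78 °C, 15 min; then 5 (1.1 equiv), −78 → 0 °C; H2O quench
Reagents that add atoms: none
Why: Bromine–lithium exchange at −78 °C is far faster than any addition of n-BuLi to the stilbene and gives an aryllithium stabilised by two ortho-methoxy groups, whose 1,2-addition to the aldehyde fixes the benzylic carbon between the two oxygens; the new carbinol centre is formed racemic on purpose because it is removed in step 3.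

Step 3
Reactants: 8 {2,6-dimethoxy-4-[(E)-2-(3-methoxyphenyl)ethenyl]phenyl}(4-methoxyphenyl)methanol
Product: 10 1,3-dimethoxy-2-(4-methoxybenzyl)-5-[2-(3-methoxyphenyl)ethyl]benzene, via saturated carbinol 9 (not isolated)
Conditions: H2 (3 atm), 10% Pd/C, EtOAc–AcOH (4:1), rt
Reagents that add atoms: none
Why: Catalytic hydrogenation saturates the stilbene C=C quickly, and the same Pd/C–H2 in acidic medium hydrogenolyses the doubly benzylic, strongly electron-rich C–OH to CH2; this erases the only stereocentre and the alkene geometry while aryl methyl ethers are untouched.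

Step 4
Reactants: 10 1,3-dimethoxy-2-(4-methoxybenzyl)-5-[2-(3-methoxyphenyl)ethyl]benzene
Product: 14 2-(4-hydroxybenzyl)-5-[2-(3-hydroxyphenyl)ethyl]-3-methoxyphenol, via monosodium phenoxide 11 (not isolated), via disodium bisphenoxide 12 (not isolated), via trisodium trisphenoxide 13 (not isolated)
Conditions: NaSEt (10 equiv), DMF, 150 °C, Ar; then 1 M HCl
Reagents that add atoms: none
Why: Thiolate SN2 O-demethylation of aryl methyl ethers cleaves one methyl on each ring, and once ring A carries a phenoxide its second methoxy would have to leave as a dianion, so exactly the one OMe of the target survives; no stereocentre is involved.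

## Compound list
1 | 4-bromo-3,5-dimethoxybenzaldehyde | COc1cc(C=O)cc(OC)c1Br | starting material
2 | diethyl (3-methoxybenzyl)phosphonate | CCOP(=O)(Cc1cccc(OC)c1)OCC | starting material
3 | potassium (diethoxyphosphoryl)(3-methoxyphenyl)methanide (phosphonate carbanion, formed in the flask) | CCOP(=O)(OCC)[CH-]c1cccc(OC)c1.[K+] | intermediate
4 | (E)-2-bromo-1,3-dimethoxy-5-[2-(3-methoxyphenyl)ethenyl]benzene | COc1cc(/C=C/c2cccc(OC)c2)cc(OC)c1Br | intermediate
5 | 4-methoxybenzaldehyde | COc1ccc(C=O)cc1 | starting material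
6 | {2,6-dimethoxy-4-[(E)-2-(3-methoxyphenyl)ethenyl]phenyl}lithium (aryllithium, formed in the flask) | COc1cc(/C=C/c2cccc(OC)c2)cc(OC)c1[Li] | intermediate
7 | lithium {2,6-dimethoxy-4-[(E)-2-(3-methoxyphenyl)ethenyl]phenyl}(4-methoxyphenyl)methanolate (racemic, formed in the flask) | COc1cc(/C=C/c2cccc(OC)c2)cc(OC)c1C([O-])c1ccc(OC)cc1.[Li+] | intermediate
8 | {2,6-dimethoxy-4-[(E)-2-(3-methoxyphenyl)ethenyl]phenyl}(4-methoxyphenyl)methanol (racemic) | COc1cc(/C=C/c2cccc(OC)c2)cc(OC)c1C(O)c1ccc(OC)cc1 | intermediate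
9 | {2,6-dimethoxy-4-[2-(3-methoxyphenyl)ethyl]phenyl}(4-methoxyphenyl)methanol (racemic, formed in the flask) | COc1cc(CCc2cccc(OC)c2)cc(OC)c1C(O)c1ccc(OC)cc1 | intermediate
10 | 1,3-dimethoxy-2-(4-methoxybenzyl)-5-[2-(3-methoxyphenyl)ethyl]benzene | COc1cc(CCc2cccc(OC)c2)cc(OC)c1Cc1ccc(OC)cc1 | intermediate
11 | sodium 3-methoxy-2-(4-methoxybenzyl)-5-[2-(3-methoxyphenyl)ethyl]phenolate (formed in the flask) | COc1cc(CCc2cccc(OC)c2)cc([O-])c1Cc1ccc(OC)cc1.[Na+] | intermediate
12 | disodium 3-{2-[3-methoxy-4-(4-methoxybenzyl)-5-oxidophenyl]ethyl}phenolate (formed in the flask) | COc1cc(CCc2cccc([O-])c2)cc([O-])c1Cc1ccc(OC)cc1.[Na+].[Na+] | intermediate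
13 | trisodium tris-phenolate of 14 (formed in the flask) | COc1cc(CCc2cccc([O-])c2)cc([O-])c1Cc1ccc([O-])cc1.[Na+].[Na+].[Na+] | intermediate
14 | 2-(4-hydroxybenzyl)-5-[2-(3-hydroxyphenyl)ethyl]-3-methoxyphenol (CNP0112925.0) | COc1cc(CCc2cccc(O)c2)cc(O)c1Cc1ccc(O)cc1 | target

## Summary
Total step count: 4. Longest linear sequence: 4 steps (1 → 4 → 8 → 10 → 14).

Steps most likely to fail, in order of risk: step 4, then step 3, then step 2.

Fallback for step 2 (butyllithium attacking the stilbene, or poor addition of the hindered aryllithium). It sets out from 4 and comes back at 10. The C–C bond is made by Pd-catalysed Negishi coupling instead of organolithium chemistry. (4-Methoxybenzyl)zinc chloride F1 is prepared from 4-methoxybenzyl chloride with Zn dust/LiCl in THF. It is coupled with 4 (Pd(OAc)2/SPhos, THF, 50 °C) to give (E)-1,3-dimethoxy-2-(4-methoxybenzyl)-5-[2-(3-methoxyphenyl)ethenyl]benzene F2. Simple alkene hydrogenation (H2, Pd/C, EtOAc) then gives 10.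

Fallback for step 3 (slow C–O hydrogenolysis, or acid-induced Friedel–Crafts self-condensation of the benzhydrol). It sets out from 8 and comes back at 10. Only the alkene is hydrogenated under neutral conditions (H2 1 atm, Pd/C, EtOAc, no acid), and the saturated carbinol 9 is isolated. The hydroxyl is then removed by ionic reduction (Et3SiH, TFA, CH2Cl2, 0 °C), in which the stabilised diarylmethyl cation is trapped by hydride to give 10. No new compound is made.

Fallback for step 4 (incomplete cleavage on rings B and C, or over-cleavage on ring A). It sets out from 1 and comes back at 14. The two ring-A oxygens are differentiated at the start and every phenol is carried as a benzyl ether, so no demethylation is needed at the end.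
- Mono-demethylation of 1 with BBr3 under stoichiometric control (CH2Cl2, −78 → 0 °C, recovered 1 recycled) gives 4-bromo-3-hydroxy-5-methoxybenzaldehyde F3.
- Benzylation (BnBr, K2CO3, DMF) gives 3-(benzyloxy)-4-bromo-5-methoxybenzaldehyde F4.
- Arbuzov reaction of 3-(benzyloxy)benzyl bromide with P(OEt)3 (neat, 130 °C) gives diethyl [3-(benzyloxy)benzyl]phosphonate F5.
- Deprotonation of F5 (KOtBu, THF) gives potassium [3-(benzyloxy)phenyl](diethoxyphosphoryl)methanide F6, which olefinates F4 to (E)-1-(benzyloxy)-5-{2-[3-(benzyloxy)phenyl]ethenyl}-2-bromo-3-methoxybenzene F7.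
- Br–Li exchange (n-BuLi, THF, −78 °C) gives {2-(benzyloxy)-4-[(E)-2-(3-(benzyloxy)phenyl)ethenyl]-6-methoxyphenyl}lithium F8. Addition to 4-(benzyloxy)benzaldehyde gives lithium {2-(benzyloxy)-4-[(E)-2-(3-(benzyloxy)phenyl)ethenyl]-6-methoxyphenyl}[4-(benzyloxy)phenyl]methanolate F9, and water quench gives racemic {2-(benzyloxy)-4-[(E)-2-(3-(benzyloxy)phenyl)ethenyl]-6-methoxyphenyl}[4-(benzyloxy)phenyl]methanol F10.
- One hydrogenation (H2, Pd/C, EtOAc–EtOH–AcOH) saturates the alkene, cleaves the three benzyl ethers and hydrogenolyses the carbinol, giving 14 directly.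

## Further compounds
F1 | step 2 | (4-methoxybenzyl)zinc chloride | COc1ccc(C[Zn]Cl)cc1
F2 | step 2 | (E)-1,3-dimethoxy-2-(4-methoxybenzyl)-5-[2-(3-methoxyphenyl)ethenyl]benzene | COc1cc(/C=C/c2cccc(OC)c2)cc(OC)c1Cc1ccc(OC)cc1
F0 | step 3 | none | none
F3 | step 4 | 4-bromo-3-hydroxy-5-methoxybenzaldehyde | COc1cc(C=O)cc(O)c1Br
F4 | step 4 | 3-(benzyloxy)-4-bromo-5-methoxybenzaldehyde | COc1cc(C=O)cc(OCc2ccccc2)c1Br
F5 | step 4 | diethyl [3-(benzyloxy)benzyl]phosphonate | CCOP(=O)(Cc1cccc(OCc2ccccc2)c1)OCC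
F6 | step 4 | potassium [3-(benzyloxy)phenyl](diethoxyphosphoryl)methanide | CCOP(=O)(OCC)[CH-]c1cccc(OCc2ccccc2)c1.[K+]
F7 | step 4 | (E)-1-(benzyloxy)-5-{2-[3-(benzyloxy)phenyl]ethenyl}-2-bromo-3-methoxybenzene | COc1cc(/C=C/c2cccc(OCc3ccccc3)c2)cc(OCc2ccccc2)c1Br
F8 | step 4 | {2-(benzyloxy)-4-[(E)-2-(3-(benzyloxy)phenyl)ethenyl]-6-methoxyphenyl}lithium | COc1cc(/C=C/c2cccc(OCc3ccccc3)c2)cc(OCc2ccccc2)c1[Li]
F9 | step 4 | lithium {2-(benzyloxy)-4-[(E)-2-(3-(benzyloxy)phenyl)ethenyl]-6-methoxyphenyl}[4-(benzyloxy)phenyl]methanolate (racemic) | COc1cc(/C=C/c2cccc(OCc3ccccc3)c2)cc(OCc2ccccc2)c1C([O-])c1ccc(OCc2ccccc2)cc1.[Li+]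
F10 | step 4 | {2-(benzyloxy)-4-[(E)-2-(3-(benzyloxy)phenyl)ethenyl]-6-methoxyphenyl}[4-(benzyloxy)phenyl]methanol (racemic) | COc1cc(/C=C/c2cccc(OCc3ccccc3)c2)cc(OCc2ccccc2)c1C(O)c1ccc(OCc2ccccc2)cc1
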